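The readings were computed on assumed constants, and the scatter is random.

I could not read the order in Ve from Sunday's and Friday's runs, since both carried 10 mol%, so I asked instead whether the Ve charged kept working.

| setting | Sunday's | Friday's | flask |
|---|---|---|---|
| Ux | 0.052 M | 0.052 M | 0.052 M |
| Ry | 0.052 M | 0.052 M | 0.052 M |
| Xo | 0.60 equiv | 0.40 equiv | 0.600 equiv |
| Ve | 10 mol% | 10 mol% | 10 mol% |
| remark | the very flask that is asked about, followed so far | run made earlier |  |

| run | time / min | Jo / % | Ux / % |
|---|---|---|---|
| Sunday's | 0.500 | 11.2 | 38.6 |
| Sunday's | 1.00 | 15.1 | 34.2 |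
| Sunday's | 2.50 | 20.8 | 29.2 |
| Sunday's | 6.00 | 25.9 | 24.7 |
| Friday's | 1.33 | 11.4 | 37.5 |
| Friday's | 4.00 | 16.6 | 33.1 |
| Friday's | 6.00 | 17.1 | 32.3 |
| Friday's | 10.0 | 18.7 | 30.7 |

(each reading ± 0.5 percentage points)

- factor on the rate of making Jo when 10% of the Ux and Ry together are converted if Ve is charged twice over
- factor on the rate when 10% of the Ux and Ry together are converted if Ve is charged at 2 mol% instead

- Ve is single-handed; Ux and Ry are mirror images of each other, charged as a racemate, each of them at the stated concentration
- no earlier run changes the charge of Ve; that part of a forecast is a guess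

I defined the activity a as the rate of making Jo divided by the mean Ux and the mean Xo left, all as fractions of the Ux and Ry together charged, assuming one Xo per Jo. In Sunday's flask a was 2.07 min⁻¹ over the first 0.500 min but 0.813 min⁻¹ between 2.50 min and 6.00 min, lower than at the start, which gave the share of activity kept, 0.392. Sunday's flask passed 10% conversion of Ux and Ry together, the mark asked about, at 0.380 min, so a first-order clock put 2 mol% at 1.90 min, later than that, and, taking the share kept as a rough stand-in for that later time, I reckoned the factor as the loading ratio times the share kept, 0.0785, with the doubled charge somewhat above 2.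

The forecast gave 2 and 0.2, saying “I assume first order”; my factor for 2 mol% was lower than its figure. The flask gives 2.43 and 0.0728.

    Xo + Ve + Ux → Ve + Jo (k = 88.0 L² mol⁻² s⁻¹)
    Xo + Ve + Ry → Ve + Wy (k = 0.830 L² mol⁻² s⁻¹)
    Ve → Qa (k = 6.30 × 10⁻⁴ s⁻¹)
    Ve ⇌ Ej (K = 2.70, k = 0.0170 s⁻¹)

The largest single effect proven on the rate at the mark is the turning of Ve into Ej, an off-cycle form, both ways: without it Sunday's flask stands at 1.43 times the actual rate. With 2 mol%, 25.1% of the catalyst is Ve at the mark. On Friday's run a read 0.920 min⁻¹ between 1.33 min and 4.00 min, lower than the 1.27 min⁻¹ read in Sunday's flask between 0.500 min and 1.00 min at a similar mean Jo, and the share kept in Friday's run, taken against Sunday's early a, read 0.444, where Sunday's own late window read 0.392.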